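**Retrosynthetic overview**
- The target is reached from a cyclopentane diol enal by acetylation of O14/O15, exchange of a silyl ether at O3 for the benzoate, and a final Wacker oxidation of a C9 vinyl group to the methyl ketone.
- The cyclopentane, the only ring, is closed last in the chain-building sequence by a C4–C15 aldol. This is the ring-A closure proposed for Euphorbia diterpenoid biosynthesis, run here in vinylogous form on the open 7,8-seco chain, with the C7 enal supplying the C4 nucleophile and the C14/C15 ketol as acceptor.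
- The acyclic keto-enal comes from cross-metathesis with methacrolein (C5=C6) and a Weinreb ketone synthesis (C15–C1).
- The C8–C15 amide comes from a dianion Ireland–Claisen rearrangement of the hydroxyacetate of an (S)-dienol, itself made by prenylboration of crotonaldehyde. The C1–C5 bromide comes from allylboration of (S)-3-bromo-2-methylpropanal.
- Ring order: one ring only, formed in step 10 after the whole carbon chain is in place.

Assumption: the SMILES is read as the (2R,3S,4S,13S,14R,15R) enantiomer in jatrophane numbering (ring C1–C4 and C15, enal C5–C7, chain C8–C14), and "(+)-Ipc" means the isopinocampheyl group derived from (−)-α-pinene.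

**Route**

Step 1
Reactants: 1 (E)-but-2-enal (crotonaldehyde); 2 3-methylbuta-1,2-diene
Product: 5 (S,E)-3,3-dimethylhepta-1,5-dien-4-ol, via prenylborane 3 (not isolated), via borinate ester 4 (not isolated)
Conditions: (+)-Ipc2BH, 2, THF, −25 °C; then 1, Et2O, −78 °C; NaOH, H2O2, 0 °C to rt
Reagents that add atoms: none
Why: Brown reverse prenylboration (allylboration through a chair Zimmerman–Traxler transition state), in which the γ-carbon of the prenylborane adds to the Re face of the enal under control of the (+)-Ipc groups to set the (S)-carbinol, as in the artemisia alcohol case.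

Step 2
Reactants: 5 (S,E)-3,3-dimethylhepta-1,5-dien-4-ol
Product: 7 (S,E)-3,3-dimethylhepta-1,5-dien-4-yl 2-hydroxyacetate, via silyl ether 6 (not isolated)
Conditions: Me3SiOCH2CO2SiMe3, (COCl)2, DMF (cat.), CH2Cl2, 0 °C to rt, evaporate; then 5, pyridine, DMAP (cat.), CH2Cl2, 0 °C to rt; citric acid, MeOH
Reagents that add atoms: 2-(trimethylsilyloxy)acetyl chloride, C[Si](C)(C)OCC(Cl)=O (made in the flask from trimethylsilyl 2-(trimethylsilyloxy)acetate, C[Si](C)(C)OCC(=O)O[Si](C)(C)C, and oxalyl chloride)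
Why: DMAP-catalysed esterification of the hindered allylic alcohol with a silyl-masked glycolyl chloride, the labile O–SiMe3 group being methanolysed on work-up so that the free hydroxyacetate needed for the dianion rearrangement is obtained in one operation without touching the stereocentre.

Step 3
Reactants: 7 (S,E)-3,3-dimethylhepta-1,5-dien-4-yl 2-hydroxyacetate
Product: 10 (2R,3S,E)-2-hydroxy-3,6,6-trimethylocta-4,7-dienoic acid, via ketene acetal 8 (not isolated), via silyl ester 9 (not isolated)
Conditions: LiN(i-Pr)2 (2.3 equiv), THF, −78 °C; Me3SiCl, −78 °C to rt; dilute aq. HCl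
Reagents that add atoms: none
Why: Dianion Ireland–Claisen rearrangement, in which the lithium-chelated (Z)-alkoxide enolate and the E-alkene react through a chair with the tertiary group equatorial, so the (S)-carbinol chirality is transferred to 13S and 14R (syn) and the new C11=C12 bond is E (this hydroxy-ester dianion variant is precedented for crotyl hydroxyacetates).

Step 4
Reactants: 10 (2R,3S,E)-2-hydroxy-3,6,6-trimethylocta-4,7-dienoic acid
Product: 11 (2R,3S,E)-2-hydroxy-N-methoxy-N,3,6,6-tetramethylocta-4,7-dienamide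
Conditions: MeNHOMe·HCl, EDC·HCl, HOBt, N-methylmorpholine, CH2Cl2, 0 °C to rt
Reagents that add atoms: N,O-dimethylhydroxylamine hydrochloride, CNOC.Cl
Why: Carbodiimide/HOBt amide coupling to the Weinreb amide, which tolerates the free α-hydroxyl and does not epimerise C14.

Step 5
Reactants: 12 (S)-3-bromo-2-methylpropan-1-ol
Product: 13 (S)-3-bromo-2-methylpropanal
Conditions: Dess–Martin periodinane, CH2Cl2, 0 °C to rt; used crude at once
Reagents that add atoms: none
Why: Dess–Martin oxidation under non-basic conditions, chosen so that the β-bromo aldehyde neither loses HBr nor epimerises before it is used.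

Step 6
Reactants: 13 (S)-3-bromo-2-methylpropanal
Product: 15 (2S,3R)-1-bromo-2-methylhex-5-en-3-ol, via borinate ester 14 (not isolated)
Conditions: (+)-Ipc2B(allyl), Et2O, −78 °C; then pH 7 buffer, H2O2, MeOH, 0 °C
Reagents that add atoms: (+)-B-allyldiisopinocampheylborane, C=CCB([C@H]1C[C@H]2C[C@@H]([C@@H]1C)C2(C)C)[C@H]1C[C@H]2C[C@@H]([C@@H]1C)C2(C)C
Why: Brown allylboration, where the (+)-Ipc reagent attacks the Re face (matched with the Felkin–Anh preference of the α-methyl aldehyde) to give the 2,3-syn alcohol, which is the C2/C3 relationship of the target.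

Step 7
Reactants: 15 (2S,3R)-1-bromo-2-methylhex-5-en-3-ol
Product: 16 tert-butyl{[(2S,3R)-1-bromo-2-methylhex-5-en-3-yl]oxy}dimethylsilane
Conditions: TBSOTf, 2,6-lutidine, CH2Cl2, −78 to 0 °C
Reagents that add atoms: tert-butyldimethylsilyl triflate, CC(C)(C)[Si](C)(C)OS(=O)(=O)C(F)(F)F
Why: Silyl ether formation, which puts a non-leaving group on O3 because any acyloxy group next to C4 would be expelled when C4 becomes nucleophilic in step 10.

Step 8
Reactants: 16 tert-butyl{[(2S,3R)-1-bromo-2-methylhex-5-en-3-yl]oxy}dimethylsilane; 11 (2R,3S,E)-2-hydroxy-N-methoxy-N,3,6,6-tetramethylocta-4,7-dienamide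
Product: 18 (4R,5R,8R,9S,10E)-4-(tert-butyldimethylsilyloxy)-8-hydroxy-5,9,12,12-tetramethyltetradeca-1,10,13-trien-7-one, via Grignard reagent 17 (not isolated)
Conditions: 16, Mg, I2 (cat.), THF, rt to 40 °C; 11, t-BuMgCl (1.05 equiv), THF, −20 °C, then 17 (1.5 equiv), −20 to 0 °C; cold 0.5 M HCl
Reagents that add atoms: none
Why: Weinreb ketone synthesis, in which the hydroxyl is first turned into its magnesium alkoxide and the chelated tetrahedral intermediate stops at the ketone stage, forming the C15–C1 bond without touching any stereocentre.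

Step 9
Reactants: 18 (4R,5R,8R,9S,10E)-4-(tert-butyldimethylsilyloxy)-8-hydroxy-5,9,12,12-tetramethyltetradeca-1,10,13-trien-7-one; 19 2-methylprop-2-enal (methacrolein)
Product: 20 (2E,5R,6R,9R,10S,11E)-5-(tert-butyldimethylsilyloxy)-9-hydroxy-2,6,10,13,13-pentamethyl-8-oxopentadeca-2,11,14-trienal
Conditions: second-generation Hoveyda–Grubbs catalyst RuCl2(H2IMes)(=CH-C6H4-2-O-i-Pr) (5–10 mol%), 19 (10 equiv), CH2Cl2, 40 °C
Reagents that add atoms: none
Why: Olefin cross-metathesis, which engages only the unhindered allyl terminus (the vinyl group on the quaternary carbon and the flanked internal alkene are inert) and gives the thermodynamic (E)-2-methyl enal.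

Step 10
Reactants: 20 (2E,5R,6R,9R,10S,11E)-5-(tert-butyldimethylsilyloxy)-9-hydroxy-2,6,10,13,13-pentamethyl-8-oxopentadeca-2,11,14-trienal
Product: 22 (E)-3-[(1S,2R,4R,5S)-5-(tert-butyldimethylsilyloxy)-2-hydroxy-2-[(1R,2S,3E)-1-hydroxy-2,5,5-trimethylhepta-3,6-dien-1-yl]-4-methylcyclopentyl]-2-methylprop-2-enal, via dienamine 21 (not isolated)
Conditions: pyrrolidine (20 mol%), PhCO2H (20 mol%), toluene, 0 °C to rt
Reagents that add atoms: none
Why: Proposed new method: pyrrolidine condenses only with the enal to give dienamine 21, whose γ-carbon C4 adds 5-exo to the C15 ketone (intramolecular vinylogous aldol); the ketol is locked by an O14–H···O=C15 hydrogen bond in a Cram-chelate-like conformer so C4 attacks on the side of H14, anti to the C13 branch, giving 15R, and the alkenyl group on C4 ends trans to the bulky C14 chain (C4 can equilibrate through the dienamine and the aldol is reversible) giving 4S; O3 (silyl ether) and O15 (free hydroxyl) are poor leaving groups so vinylogous E1cB loss is held back, and the still-masked C9 vinyl group removes a competing ketone; the closest known reaction types are dienamine γ-functionalisation of α-branched enals and amine-catalysed intramolecular ketone aldol cyclisation of the Hajos–Parrish kind, and the C4–C15 bond is the aldol closure proposed for ring A in the biosynthesis.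

Step 11
Reactants: 22 (the cyclopentane diol enal of step 10)
Product: 23 (E)-3-[(1S,2R,4R,5S)-2-acetoxy-2-[(1R,2S,3E)-1-acetoxy-2,5,5-trimethylhepta-3,6-dien-1-yl]-5-(tert-butyldimethylsilyloxy)-4-methylcyclopentyl]-2-methylprop-2-enal
Conditions: Ac2O (excess), DMAP (3 equiv), Et3N, CH2Cl2, rt to 40 °C
Reagents that add atoms: acetic anhydride, CC(=O)OC(C)=O
Why: DMAP-catalysed acetylation of the secondary O14 and, more slowly, the tertiary O15 hydroxyl, under nucleophilic catalysis that does not convert the enal into an acylal and is too weakly basic to deprotonate C4.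

Step 12
Reactants: 23 (the diacetate silyl ether of step 11)
Product: 24 (E)-3-[(1S,2R,4R,5S)-2-acetoxy-2-[(1R,2S,3E)-1-acetoxy-2,5,5-trimethylhepta-3,6-dien-1-yl]-5-hydroxy-4-methylcyclopentyl]-2-methylprop-2-enal
Conditions: HF·pyridine, pyridine, THF, 0 °C to rt
Reagents that add atoms: none
Why: Fluoride-mediated desilylation under buffered acidic conditions, which frees O3 without acetyl migration or loss of the acetates.

Step 13
Reactants: 24 (the C3 alcohol of step 12)
Product: 25 (E)-3-[(1S,2R,4R,5S)-2-acetoxy-2-[(1R,2S,3E)-1-acetoxy-2,5,5-trimethylhepta-3,6-dien-1-yl]-5-(benzoyloxy)-4-methylcyclopentyl]-2-methylprop-2-enal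
Conditions: BzCl, pyridine, DMAP (cat.), CH2Cl2, 0 °C to rt
Reagents that add atoms: benzoyl chloride, O=C(Cl)c1ccccc1
Why: DMAP-catalysed benzoylation of the only free hydroxyl, with retention at C3.

Step 14
Reactants: 25 (the benzoate of step 13)
Product: 26 (E)-3-[(1S,2R,4R,5S)-2-acetoxy-2-[(1R,2S,3E)-1-acetoxy-2,5,5-trimethyl-6-oxohept-3-en-1-yl]-5-(benzoyloxy)-4-methylcyclopentyl]-2-methylprop-2-enal (target)
Conditions: PdCl2 (10 mol%), CuCl (20 mol%), O2 (1 atm), DMF/H2O (7:1), rt
Reagents that add atoms: water, O (source of the ketone oxygen; dioxygen, O=O, is the terminal oxidant)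
Why: Tsuji–Wacker oxidation, in which Markovnikov hydroxypalladation of the only monosubstituted alkene gives the C9 methyl ketone while the enal and the hindered internal alkene do not react.

**Compound list**

1 | (E)-but-2-enal (crotonaldehyde) | C/C=C/C=O | starting material
2 | 3-methylbuta-1,2-diene | CC(C)=C=C | starting material
3 | (+)-B-(3-methylbut-2-en-1-yl)diisopinocampheylborane | CC(C)=CCB([C@H]1C[C@H]2C[C@@H]([C@@H]1C)C2(C)C)[C@H]1C[C@H]2C[C@@H]([C@@H]1C)C2(C)C | intermediate
4 | (S,E)-3,3-dimethylhepta-1,5-dien-4-yl (+)-diisopinocampheylborinate | C/C=C/[C@H](OB([C@H]1C[C@H]2C[C@@H]([C@@H]1C)C2(C)C)[C@H]1C[C@H]2C[C@@H]([C@@H]1C)C2(C)C)C(C)(C)C=C | intermediate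
5 | (S,E)-3,3-dimethylhepta-1,5-dien-4-ol | C/C=C/[C@H](O)C(C)(C)C=C | intermediate
6 | (S,E)-3,3-dimethylhepta-1,5-dien-4-yl 2-(trimethylsilyloxy)acetate | C/C=C/[C@H](OC(=O)CO[Si](C)(C)C)C(C)(C)C=C | intermediate
7 | (S,E)-3,3-dimethylhepta-1,5-dien-4-yl 2-hydroxyacetate | C/C=C/[C@H](OC(=O)CO)C(C)(C)C=C | intermediate
8 | (S,E)-4-{[(Z)-1,2-bis(trimethylsilyloxy)ethenyl]oxy}-3,3-dimethylhepta-1,5-diene | C/C=C/[C@H](O/C(O[Si](C)(C)C)=C/O[Si](C)(C)C)C(C)(C)C=C | intermediate
9 | trimethylsilyl (2R,3S,E)-3,6,6-trimethyl-2-(trimethylsilyloxy)octa-4,7-dienoate | C[Si](C)(C)OC(=O)[C@H](O[Si](C)(C)C)[C@@H](C)/C=C/C(C)(C)C=C | intermediate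
10 | (2R,3S,E)-2-hydroxy-3,6,6-trimethylocta-4,7-dienoic acid | OC(=O)[C@H](O)[C@@H](C)/C=C/C(C)(C)C=C | intermediate
11 | (2R,3S,E)-2-hydroxy-N-methoxy-N,3,6,6-tetramethylocta-4,7-dienamide | CON(C)C(=O)[C@H](O)[C@@H](C)/C=C/C(C)(C)C=C | intermediate
12 | (S)-3-bromo-2-methylpropan-1-ol | BrC[C@@H](C)CO | starting material
13 | (S)-3-bromo-2-methylpropanal | BrC[C@@H](C)C=O | intermediate
14 | (2S,3R)-1-bromo-2-methylhex-5-en-3-yl (+)-diisopinocampheylborinate | BrC[C@@H](C)[C@H](OB([C@H]1C[C@H]2C[C@@H]([C@@H]1C)C2(C)C)[C@H]1C[C@H]2C[C@@H]([C@@H]1C)C2(C)C)CC=C | intermediate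
15 | (2S,3R)-1-bromo-2-methylhex-5-en-3-ol | BrC[C@@H](C)[C@H](O)CC=C | intermediate
16 | tert-butyl{[(2S,3R)-1-bromo-2-methylhex-5-en-3-yl]oxy}dimethylsilane | BrC[C@@H](C)[C@H](O[Si](C)(C)C(C)(C)C)CC=C | intermediate
17 | [(2S,3R)-3-(tert-butyldimethylsilyloxy)-2-methylhex-5-en-1-yl]magnesium bromide | Br[Mg]C[C@@H](C)[C@H](O[Si](C)(C)C(C)(C)C)CC=C | intermediate
18 | (4R,5R,8R,9S,10E)-4-(tert-butyldimethylsilyloxy)-8-hydroxy-5,9,12,12-tetramethyltetradeca-1,10,13-trien-7-one | O[C@H]([C@@H](C)/C=C/C(C)(C)C=C)C(=O)C[C@@H](C)[C@H](O[Si](C)(C)C(C)(C)C)CC=C | intermediate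
19 | 2-methylprop-2-enal (methacrolein) | CC(=C)C=O | starting material
20 | (2E,5R,6R,9R,10S,11E)-5-(tert-butyldimethylsilyloxy)-9-hydroxy-2,6,10,13,13-pentamethyl-8-oxopentadeca-2,11,14-trienal | O[C@H]([C@@H](C)/C=C/C(C)(C)C=C)C(=O)C[C@@H](C)[C@H](O[Si](C)(C)C(C)(C)C)C/C=C(\C)C=O | intermediate
21 | N-pyrrolidinyl (1E,3E)-dienamine of 20 (N–C7=C6(Me)–C5=C4) | O[C@H]([C@@H](C)/C=C/C(C)(C)C=C)C(=O)C[C@@H](C)[C@H](O[Si](C)(C)C(C)(C)C)/C=C/C(C)=C/N1CCCC1 | intermediate
22 | (E)-3-[(1S,2R,4R,5S)-5-(tert-butyldimethylsilyloxy)-2-hydroxy-2-[(1R,2S,3E)-1-hydroxy-2,5,5-trimethylhepta-3,6-dien-1-yl]-4-methylcyclopentyl]-2-methylprop-2-enal | O[C@H]([C@@H](C)/C=C/C(C)(C)C=C)[C@@]1(O)C[C@@H](C)[C@H](O[Si](C)(C)C(C)(C)C)[C@@H]1/C=C(\C)C=O | intermediate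
23 | (E)-3-[(1S,2R,4R,5S)-2-acetoxy-2-[(1R,2S,3E)-1-acetoxy-2,5,5-trimethylhepta-3,6-dien-1-yl]-5-(tert-butyldimethylsilyloxy)-4-methylcyclopentyl]-2-methylprop-2-enal | CC(=O)O[C@H]([C@@H](C)/C=C/C(C)(C)C=C)[C@@]1(OC(C)=O)C[C@@H](C)[C@H](O[Si](C)(C)C(C)(C)C)[C@@H]1/C=C(\C)C=O | intermediate
24 | (E)-3-[(1S,2R,4R,5S)-2-acetoxy-2-[(1R,2S,3E)-1-acetoxy-2,5,5-trimethylhepta-3,6-dien-1-yl]-5-hydroxy-4-methylcyclopentyl]-2-methylprop-2-enal | CC(=O)O[C@H]([C@@H](C)/C=C/C(C)(C)C=C)[C@@]1(OC(C)=O)C[C@@H](C)[C@H](O)[C@@H]1/C=C(\C)C=O | intermediate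
25 | (E)-3-[(1S,2R,4R,5S)-2-acetoxy-2-[(1R,2S,3E)-1-acetoxy-2,5,5-trimethylhepta-3,6-dien-1-yl]-5-(benzoyloxy)-4-methylcyclopentyl]-2-methylprop-2-enal | CC(=O)O[C@H]([C@@H](C)/C=C/C(C)(C)C=C)[C@@]1(OC(C)=O)C[C@@H](C)[C@H](OC(=O)c2ccccc2)[C@@H]1/C=C(\C)C=O | intermediate
26 | (E)-3-[(1S,2R,4R,5S)-2-acetoxy-2-[(1R,2S,3E)-1-acetoxy-2,5,5-trimethyl-6-oxohept-3-en-1-yl]-5-(benzoyloxy)-4-methylcyclopentyl]-2-methylprop-2-enal | CC(=O)O[C@H]([C@@H](C)/C=C/C(C)(C)C(C)=O)[C@@]1(OC(C)=O)C[C@@H](C)[C@H](OC(=O)c2ccccc2)[C@@H]1/C=C(\C)C=O | target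

**Step count and risks**

Total step count: 14. Longest linear sequence: 11 steps (steps 1–4 and 8–14, from crotonaldehyde); the bromide branch is 3 steps (5–7).

The three steps most likely to fail:

Step 10, the ring closure. The dienamine may form slowly from the α-branched enal, the hindered ketone may not be attacked, the adduct may dehydrate, or the C15/C4 configuration may not follow the hydrogen-bonded model. The fallback keeps the same C4–C15 aldol bond but replaces amine catalysis by a two-stage, metal-chelated vinylogous Mukaiyama aldol. It sets out from 20: TMSOTf and Et3N in CH2Cl2 at −78 °C give the bis-silylated dienol ether F1, which carries an O14 trimethylsilyl ether and a (1E,3E)-1-trimethylsilyloxy diene. TiCl4 in CH2Cl2 at −78 °C then exchanges the O14–Si bond for an O–Ti bond, so a five-membered titanium chelate of the ketol activates C15 and exposes the same face, and the γ-carbon C4 of the silyl dienol ether closes the ring. Aqueous acid work-up returns to the route at 22.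

Step 11, acetylation of the hindered tertiary O15 hydroxyl next to the base-sensitive C4–H. If O15 resists, the fallback delivers the acetyl group through a cyclic orthoester instead of by direct acylation. It sets out from 22: trimethyl orthoacetate and PPTS give the 14,15-cyclic orthoacetate F2. Kinetic hydrolysis with aqueous acetic acid releases the more acidic secondary hydroxyl and leaves the ester on the tertiary oxygen (the logic used to make 17-esters of corticosteroids), giving the 15-O-acetyl 14-alcohol F3. Routine Ac2O/pyridine acetylation of O14 rejoins the route at 23.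

Step 8, the fragment union. Magnesium insertion into 16 passes through a surface-bound 5-hexenyl-type radical that can cyclise, and the amide carries a free hydroxyl. The fallback changes the way the C1 carbanion is made. It sets out from 16 and 11: NaI in acetone converts 16 into the iodide F4. t-BuLi (2.1 equiv, pentane/Et2O, −78 °C) gives the alkyllithium F5 by lithium–iodine exchange, which involves no free alkyl radical and leaves the hexenyl chain uncyclised at −78 °C. F5 is added at −78 °C to 11 that has first been deprotonated with LiN(SiMe3)2, and acidic work-up returns to the route at 18.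

**Further compounds**

F1 | step 10 | O14-trimethylsilyl ether and (1E,3E)-1-trimethylsilyloxy-diene derived from 20 | C[Si](C)(C)O[C@H]([C@@H](C)/C=C/C(C)(C)C=C)C(=O)C[C@@H](C)[C@H](O[Si](C)(C)C(C)(C)C)/C=C/C(C)=C/O[Si](C)(C)C
F2 | step 11 | 14,15-O-(1-methoxyethylidene) cyclic orthoacetate of 22 | COC2(C)O[C@H]([C@@H](C)/C=C/C(C)(C)C=C)[C@@]1(O2)C[C@@H](C)[C@H](O[Si](C)(C)C(C)(C)C)[C@@H]1/C=C(\C)C=O
F3 | step 11 | 15-O-acetyl 14-hydroxy derivative of 22 | O[C@H]([C@@H](C)/C=C/C(C)(C)C=C)[C@@]1(OC(C)=O)C[C@@H](C)[C@H](O[Si](C)(C)C(C)(C)C)[C@@H]1/C=C(\C)C=O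
F4 | step 8 | tert-butyl{[(2S,3R)-1-iodo-2-methylhex-5-en-3-yl]oxy}dimethylsilane | IC[C@@H](C)[C@H](O[Si](C)(C)C(C)(C)C)CC=C
F5 | step 8 | [(2R,3R)-3-(tert-butyldimethylsilyloxy)-2-methylhex-5-en-1-yl]lithium | [Li]C[C@@H](C)[C@H](O[Si](C)(C)C(C)(C)C)CC=C
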